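The numbers of this flask belong to no real substance; the flask was simulated.

The slowness of this chemistry tempted me to give the next run the 12 d of delta and not the 6.0 d of zeta, so before charging it I wanted to know what those extra days buy.

all flasks: starting material 0.15 M; protic impurity 0.0750 M
- zeta: time 6.0 d
- delta: time 12 d

    starting material + protic impurity → quenched substrate (k1 = 1.1 L mol⁻¹ h⁻¹)
    starting material → target (k2 = 0.066 h⁻¹)
    2 starting material → self-condensation product (k3 = 0.74 L mol⁻¹ h⁻¹)
    starting material ⇌ other conformer, settled at all times (K4 = 1.6)
    other conformer ⇌ third conformer (K5 = 2.5, k5 = 0.041 h⁻¹)
    other conformer → isomer of the product (k6 = 0.13 h⁻¹)
    third conformer → third product (k7 = 0.021 h⁻¹)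

- in percentages every species weighs as the starting material in it: one self-condensation product counts as two
- two of one species on the left: rate k times its square, two consumed each time
- run time (zeta): 6.0 d

- which of these there is most of at the end, counted by the starting material in it, zeta (other conformer / third product / isomer of the product / target)
- which of these there is most of at the end, counted by the starting material in it, delta (other conformer / third product / isomer of the product / target)
- final amount of the leader among these, as a percentage of the starting material charged, in zeta
- final amount of the leader among these, as a percentage of the starting material charged, in delta

I followed one molecule through the pool, by which I mean starting material and other conformer together, held at balance with 1.6 of the second to each of the first. Counted per molecule in the starting-material form, the exits weigh 0.066 h⁻¹ to target, 0.208 h⁻¹ to isomer of the product and 0.0825 h⁻¹ to quenched substrate, taking c(protic impurity) as charged. The third conformer is a side room: 56.1 % of what enters goes on to third product and the rest returns, so that exit weighs 0.0368 h⁻¹.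

Target and isomer of the product leave the same pool by first-order steps, so c(starting material) cancels from their ratio. This gives the selectivity factor S, the isomer of the product formed per target formed, 3.15.

The exits sum to 0.393 h⁻¹, so I reckoned 52.9 % in zeta and 52.9 % in delta, with isomer of the product leading zeta and isomer of the product leading delta. Self-condensation starts at a weight of 0.0854 h⁻¹, close to the quench, but that weight falls as the pool thins, so I left it out and expected the flask somewhat under my figure. The pool's half-life by these exits is 0.191 d, much shorter than zeta's time, so I expected delta to add no isomer of the product.

The forecast named isomer of the product for zeta and isomer of the product for delta, at 51 % and 51.2 %, lower than mine, and it called the two yields essentially the same since both runs lie “far beyond the pool's lifetime of a few tens of hours”.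

The simulation gave isomer of the product in zeta and isomer of the product in delta, at 49.8 % and 49.8 %, so the forecast stood, and the extra days of delta were not the reason for any gain. Target in zeta read 15.8 %, a ratio of 3.15, which is S. With the quench struck out of zeta, isomer of the product rose from 49.8 % to 59.5 %, so my decision went to the impurity, not the clock. In the neighbour like zeta but charged with 0.38 M of starting material, self-condensation product reached 20.2 % and isomer of the product 45.4 %, from which S gives target 14.4 % against the 14.4 % that flask held.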